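## The problem

The target (28) is a biflavonoid. C8 of a 5-hydroxy-7,4'-dimethoxyflavone is bonded to C3' of ring B of a (2S)-5-hydroxy-7-methoxyflavanone. Ring B carries its free hydroxyl at C4', ortho to the interflavonoid bond, and the flavanone C2 at C1', para to that hydroxyl.

The interflavonoid bond is flanked by the C7 methoxy group and the pyranone oxygen on the flavone side and by the C4' hydroxyl on the other. It is therefore a hindered biaryl bond, and it must sit at C8 and not at the less crowded C6.

The only stereocentre is flavanone C2. It is benzylic, bonded to the ring oxygen and β to the ketone, so it racemises by reversible opening to the 2'-hydroxychalcone in base, and the electron-rich ring B makes hot acid a concern as well. Nothing else in the molecule can control it, because the biaryl axis carries no descriptor and is remote. It must be set by a catalyst, late, and then kept away from base.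

The flavone carbonyl is a vinylogous ester. Aluminium hydrides and warm organometallic reagents attack it, and hot alkali opens the pyranone ring. Three phenols (two chelated at C5, one free) have to be told apart from three methyl ethers.

The feature that allows a cycloaddition route is the pattern of ring B. C3', C4', C5' and C6' map onto a 1-methoxy-3-silyloxydiene whose silyloxy carbon becomes C4' and whose substituted terminus becomes C3'. C1' and C2' map onto a propiolate. Ring B can thus be grown onto a flavone that carries only a four-carbon chain at C8.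

## Retrosynthesis

**28 from 27.** No skeletal bond is cut; three O–benzyl bonds are. Benzyl ethers on the two chelated C5 hydroxyls and on the C4' hydroxyl separate the phenols from the methyl ethers throughout. Neutral hydrogenolysis is then the only reaction the labile C2 centre sees after it is made. Late Lewis-acid demethylation would put that centre at risk and would have to distinguish five methyl ethers. The forward step must leave the flavone C2=C3 bond, the flavanone ketone and the benzylic C2–O1 bond alone.

**27 from 24, and 24 from 20 and 23.** The flavanone O1–C2 bond is cut (oxa-Michael), then the C2–C3 bond as the C=C of a Knoevenagel adduct. The ester at C3 activates the acceptor enough for a bifunctional thiourea to control the facial sense, and it then leaves as CO2. The neighbouring cuts are weaker here: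
- cyclisation of a plain 2'-hydroxychalcone is reversible and poorly enantioselective;
- conjugate arylation of a chromone would need ring B as an arylboron reagent, not an aldehyde;
- Mitsunobu closure at a para-alkoxybenzylic carbinol invites ionisation.

The precursors are the biaryl aldehyde 20 and the small ketoester 23. The forward steps must condense without premature racemic ring closure, add to one face, and decarboxylate without ring opening.

**23 from 22 from 21.** The bond between the acetyl carbon and the ester carbonyl is cut (C-acylation of the ketone enolate with Boc2O). One of the two equivalent hydroxyls of 21 is benzylated first; the other stays free to become O1.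

**20 from 19, 17, 16 and 15.** No skeletal change: phenol benzylation and ester-to-aldehyde adjustment. The route goes through acid 17 and its mixed anhydride 18, because borohydride leaves the flavone carbonyl alone and aluminium hydrides do not. The forward steps must be chemoselective for the benzoate carbon.

**15 from 12 and 13 (key cut).** The C2'–C3' and C1'–C6' bonds of ring B are cut, back to silyloxydiene 12 and methyl propiolate 13. The obvious neighbour is the C8–C3' biaryl bond itself, which would demand a cross-coupling with three ortho substituents at a halogenated flavone. In the chosen cut that bond already exists as an unhindered sp2–sp3 bond, and the second ring is built around it. The hydroxyl (ortho to the flavone) and the ester (para to the hydroxyl) arrive in the same step. The forward reaction must be regioselective, must tolerate the bulky diene terminus, and must aromatise cleanly.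

**12 from 11, 10, 9, and 7 with 8.** In turn: the O–Si bond (enol silylation of enone 11), the C–OMe bond (methanol addition to ynone 10), an oxidation level (alcohol 9), and the carbinol–alkyne bond (ethynylmagnesium bromide 8 on aldehyde 7). Each step is a standard transformation on a short chain; the only demand is that the flavone carbonyl is left alone.

**7 from 6, 5, 4, 3, and 1 with 2.** The aldehyde comes from cleavage of the allyl C=C of 6. The C8–CH2 bond is cut by an aromatic Claisen rearrangement of 4. The O-methyl, O-benzyl and O-allyl bonds lead back to acacetin 1 and allyl bromide 2. Acacetin supplies the whole flavone with the 4'-methoxy group in place. The [3,3] shift delivers carbon only ortho to O7. Benzylating O5 before the rearrangement removes the hydrogen-bonded chelate that would otherwise favour C6.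

## Roads not taken

**Alternative 1:** Ring A of the flavanone is cut at C8–C8a and C4a–C5. This leads back to the (S)-2-aryl-5-(phenylsulfinyl)dihydropyranone A2 and 1,3-dimethoxy-1-(trimethylsilyloxy)buta-1,3-diene A3. On gentle heating they would undergo a [4+2] cycloaddition, and loss of the sulfinyl group and one alkoxy group would aromatise the adduct to the dibenzyl ether A1.
- Merits: the stereocentre would come from a catalytic asymmetric hetero-Diels–Alder reaction of aldehyde 20, a broadly reliable reaction class for aromatic aldehydes. The 5-hydroxy-7-methoxy pattern is built in, and the chelated hydroxyl appears unprotected, so one benzyl group fewer is needed than in the chosen plan.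
- Weak points: the dihydropyranone is a push–pull alkene and a poor dienophile until the sulfinyl group is installed at its α-carbon, which costs several steps. The annulation and the release of an acidic sulfur by-product happen with the stereocentre already in place, β to a ketone and on an oxygen leaving group, so retro-oxa-Michael racemisation is possible. The cut also does nothing for the biaryl bond and needs the same aldehyde 20.
- Comparison: from 20 the chosen plan reaches the target in three steps, against about six here. Alternative 1 probably has the more general source of enantioselectivity. Against that, the chosen plan has a ring closure precedented on flavanone substrates themselves and no dependence on a little-explored sulfinyl dienophile.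

**Alternative 2:** The flavanone C4–C4a bond is cut, back to the (S)-3-aryl-3-(3,5-dimethoxyphenoxy)propanoic acid A5. Activation with a perfluoroacyl anhydride and intramolecular Friedel–Crafts acylation onto the symmetrical, highly activated phenoxy ring would give the acetate A4 with C2 untouched.
- Merits: the closure is regiochemically unambiguous and very favourable, and it is not a conjugate addition, so it has no built-in racemisation equilibrium. The stereocentre would derive from a well-established asymmetric carbonyl reduction followed by etherification with inversion.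
- Weak points: the etherification of a secondary benzylic alcohol can lose stereochemical purity through ionisation. The strongly acidic acylation can ionise the benzylic aryl ether or eliminate it to a cinnamic acid, which is why the ring B oxygen has to be acetylated. A4 carries methyl ethers on both C5 oxygens, so two chelation-directed demethylations with a boron trihalide must spare three other methyl ethers and not open the flavanone. The biaryl is again presupposed.
- Comparison: for enantiopurity this route is arguably safer than an organocatalytic step on a new, elaborate substrate. The chosen plan sets against it that phenols and methyl ethers are differentiated from the first steps, and that the end of the route is one neutral hydrogenolysis.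

**Alternative 3:** The flavone pyranone ring is cut at C4a–C4, C4–C3 and O1–C2. Iodophenol A7, carbon monoxide A9 and 4-ethynylanisole A8 would be joined by a palladium-catalysed carbonylative Sonogashira coupling in an amine, followed by 6-endo closure, to give the bromide A6.
- Merits: the step is highly convergent. The biaryl is made beforehand on simple arenes, and the bromide is a handle for the aldehyde. In step count this is probably the shortest way to a biaryl flavone aldehyde.
- Weak points: oxidative addition must occur at an electron-rich iodide flanked by a hydroxyl and a methoxy group. Closure to an aurone (5-exo) and non-carbonylative coupling to a benzofuran compete, and the aryl bromide must stay inert. A6 carries a C5 methyl ether that needs late selective cleavage. Turning the bromide into a formyl group cannot use an organolithium next to the flavone carbonyl. The biaryl coupling that precedes all this still has three ortho substituents and a phloroglucinol-type partner prone to protodeboronation.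
- Comparison: this road is ahead on step economy for the biaryl part. The chosen plan sets against it that the complete, correctly substituted flavone is bought, that C8 is selected by a sigmatropic shift and ring B by matched cycloaddition polarity, and that no hindered aryl–aryl coupling or late methyl ether cleavage is needed.

Key step: step 10

## Assumptions

- The C8–C3' axis is taken as not configurationally stable (the target carries no axial descriptor), so only C2 is controlled.
- The quinidine-derived thiourea is taken as the pseudo-enantiomer that gives the (2S) series; should the sense be opposite on this substrate, the quinine-derived pseudo-enantiomer is used with nothing else changed.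
- 2',6'-Dihydroxy-4'-methoxyacetophenone (21) is taken as a purchasable starting material.

## Route

Step 1
Reactants: 1 acacetin (5,7-dihydroxy-4'-methoxyflavone); 2 allyl bromide
Product: 3 7-allyloxy-5-hydroxy-4'-methoxyflavone
Conditions: K2CO3, DMF, 23 °C
Reagents that add atoms: none
Why: Williamson etherification; the C7 hydroxyl is the acidic, unchelated phenol, whereas the C5 hydroxyl is tied up in a hydrogen bond to the carbonyl and should stay free under these mild conditions.

Step 2
Reactants: 3 7-allyloxy-5-hydroxy-4'-methoxyflavone
Product: 4 7-allyloxy-5-benzyloxy-4'-methoxyflavone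
Conditions: BnBr, K2CO3, KI (cat.), DMF, 70 °C
Reagents that add atoms: benzyl bromide, BrCc1ccccc1
Why: Williamson etherification of the chelated phenol under more forcing conditions; it protects O5 for the organometallic and silylation steps and removes the chelate before the rearrangement.

Step 3
Reactants: 4 7-allyloxy-5-benzyloxy-4'-methoxyflavone
Product: 5 8-allyl-5-benzyloxy-7-hydroxy-4'-methoxyflavone
Conditions: PhNEt2, 200 °C (sealed tube or microwave)
Reagents that add atoms: none
Why: Aromatic Claisen rearrangement ([3,3] shift then tautomerisation); in a chromone without a chelated C5 hydroxyl the C7–C8 bond has the higher double-bond character (as in 2-naphthyl allyl ethers), so migration to C8 should dominate over C6.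

Step 4
Reactants: 5 8-allyl-5-benzyloxy-7-hydroxy-4'-methoxyflavone
Product: 6 8-allyl-5-benzyloxy-7,4'-dimethoxyflavone
Conditions: MeI, K2CO3, acetone, reflux
Reagents that add atoms: iodomethane, CI
Why: Williamson methylation of the only free phenol.

Step 5
Reactants: 6 8-allyl-5-benzyloxy-7,4'-dimethoxyflavone
Product: 7 2-(5-benzyloxy-7,4'-dimethoxyflavon-8-yl)acetaldehyde
Conditions: OsO4 (2 mol%), NaIO4, 2,6-lutidine, dioxane/H2O, 23 °C
Reagents that add atoms: osmium tetroxide, O=[Os](=O)(=O)=O (source of the aldehyde oxygen, regenerated by sodium periodate, [Na+].[O-]I(=O)(=O)=O)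
Why: Lemieux–Johnson oxidative cleavage; the terminal monosubstituted alkene is dihydroxylated far faster than the electron-poor, conjugated flavone C2=C3 bond, and lutidine suppresses over-oxidation; the aldehyde is used crude.

Step 6
Reactants: 7 2-(5-benzyloxy-7,4'-dimethoxyflavon-8-yl)acetaldehyde; 8 ethynylmagnesium bromide
Product: 9 rac-1-(5-benzyloxy-7,4'-dimethoxyflavon-8-yl)but-3-yn-2-ol
Conditions: HC≡CMgBr (1.5 equiv), THF, −78 → −20 °C; aq. NH4Cl
Reagents that add atoms: none
Why: Grignard 1,2-addition; at low temperature the aldehyde is far more electrophilic than the vinylogous-ester carbonyl of the flavone, and the weakly basic sp-carbanion limits enolisation; the new carbinol centre is racemic and is oxidised away in step 7.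

Step 7
Reactants: 9 rac-1-(5-benzyloxy-7,4'-dimethoxyflavon-8-yl)but-3-yn-2-ol
Product: 10 1-(5-benzyloxy-7,4'-dimethoxyflavon-8-yl)but-3-yn-2-one
Conditions: Dess–Martin periodinane, NaHCO3, CH2Cl2, 0 → 23 °C
Reagents that add atoms: none
Why: Dess–Martin oxidation of a secondary propargylic alcohol under buffered, non-basic conditions that should not isomerise the benzylic ynone.

Step 8
Reactants: 10 1-(5-benzyloxy-7,4'-dimethoxyflavon-8-yl)but-3-yn-2-one
Product: 11 (E)-1-(5-benzyloxy-7,4'-dimethoxyflavon-8-yl)-4-methoxybut-3-en-2-one
Conditions: MeOH, DABCO (10 mol%), CH2Cl2, 0 → 23 °C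
Reagents that add atoms: methanol, CO
Why: Tertiary-amine-catalysed conjugate addition (oxa-Michael) of methanol to a terminal ynone, which should give the E β-methoxy enone as the thermodynamic isomer.

Step 9
Reactants: 11 (E)-1-(5-benzyloxy-7,4'-dimethoxyflavon-8-yl)-4-methoxybut-3-en-2-one
Product: 12 5-benzyloxy-8-[(1Z,3E)-2-(tert-butyldimethylsilyloxy)-4-methoxybuta-1,3-dien-1-yl]-7,4'-dimethoxyflavone
Conditions: TBSOTf, Et3N, Et2O/CH2Cl2, −78 → 0 °C
Reagents that add atoms: tert-butyldimethylsilyl trifluoromethanesulfonate, CC(C)(C)[Si](C)(C)OS(=O)(=O)C(F)(F)F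
Why: Soft enolisation and O-silylation; the benzylic CH2 is the only enolisable position, and the Z enol ether (aryl cis to the silyloxy group, trans to the dienyl chain) is expected for benzyl ketones because it avoids allylic strain; the diene is filtered through base-washed silica and used at once.

Step 10
Reactants: 12 5-benzyloxy-8-[(1Z,3E)-2-(tert-butyldimethylsilyloxy)-4-methoxybuta-1,3-dien-1-yl]-7,4'-dimethoxyflavone; 13 methyl propiolate
Product: 15 methyl 3-(5-benzyloxy-7,4'-dimethoxyflavon-8-yl)-4-hydroxybenzoate, via silyloxycyclohexadiene cycloadduct 14 (not isolated)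
Conditions: 13 (5 equiv), toluene, 110 °C, sealed tube; concentrate; then Bu4NF, THF, 0 °C; 1 M HCl work-up
Reagents that add atoms: none
Why: Normal-electron-demand [4+2] cycloaddition, concerted but asynchronous: the aryl-bearing diene terminus is the most nucleophilic carbon, since the silyloxy group and, through the diene, the methoxy group both push onto it, and it bonds to the unsubstituted β-carbon of the propiolate (C3'–C2'), while the methoxy-bearing terminus closes onto the ester-bearing carbon (C1'–C6'). The closest known reaction type is the cycloaddition of 1-methoxy-3-silyloxybutadienes with propiolates, which after loss of methanol gives 4-hydroxybenzoates. Ring B is closed as a six-membered carbocycle in the cycloaddition itself, an intermolecular [4+2] closure in which both new bonds are made in one event. Fluoride then cleaves the silyl enol ether of 14, the enolate expels methoxide and the dienone tautomerises to phenol 15; any aryl silyl ether formed by thermal loss of methanol is cleaved to the same phenol. No stereocentre is created, because the two sp3 carbons of 14 are destroyed on aromatisation and the new axis is not a controlled stereo-element. The selectivity needed is regiochemical (ester para and flavone ortho to the hydroxyl), and the matched polarisation of diene and alkynoate secures it. The Z enol ether geometry keeps the flavone on the outer side of the s-cis diene, and the linear alkyne presents its hydrogen-bearing carbon to the hindered terminus, which keeps the steric demand low.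

Step 11
Reactants: 15 methyl 3-(5-benzyloxy-7,4'-dimethoxyflavon-8-yl)-4-hydroxybenzoate
Product: 16 methyl 4-benzyloxy-3-(5-benzyloxy-7,4'-dimethoxyflavon-8-yl)benzoate
Conditions: BnBr, K2CO3, DMF, 60 °C
Reagents that add atoms: benzyl bromide, BrCc1ccccc1
Why: Williamson etherification of the acidic para-acyl phenol; the benzyl ether keeps this phenol out of the condensation and the organocatalytic step.

Step 12
Reactants: 16 methyl 4-benzyloxy-3-(5-benzyloxy-7,4'-dimethoxyflavon-8-yl)benzoate
Product: 17 4-benzyloxy-3-(5-benzyloxy-7,4'-dimethoxyflavon-8-yl)benzoic acid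
Conditions: LiOH·H2O, THF/MeOH/H2O, 45 °C; then 1 M HCl
Reagents that add atoms: lithium hydroxide (hydroxide oxygen), [Li+].[OH-]
Why: Ester saponification; mild aqueous LiOH should not open the pyranone ring, which needs hot concentrated alkali.

Step 13
Reactants: 17 4-benzyloxy-3-(5-benzyloxy-7,4'-dimethoxyflavon-8-yl)benzoic acid
Product: 19 5-benzyloxy-8-[2-benzyloxy-5-(hydroxymethyl)phenyl]-7,4'-dimethoxyflavone, via isobutyl carbonic mixed anhydride 18 (not isolated)
Conditions: i-BuOCOCl, N-methylmorpholine, THF, −15 °C; then NaBH4, H2O, 0 °C
Reagents that add atoms: none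
Why: Mixed-anhydride activation followed by borohydride reduction; NaBH4 attacks the activated aroyl carbonyl, whereas flavone carbonyls (vinylogous esters) are not reduced by borohydride at 0 °C, which avoids the aluminium hydrides that would reduce the flavone.

Step 14
Reactants: 19 5-benzyloxy-8-[2-benzyloxy-5-(hydroxymethyl)phenyl]-7,4'-dimethoxyflavone
Product: 20 4-benzyloxy-3-(5-benzyloxy-7,4'-dimethoxyflavon-8-yl)benzaldehyde
Conditions: MnO2, CH2Cl2, 23 °C
Reagents that add atoms: none
Why: MnO2 oxidation of an electron-rich benzylic alcohol, which stops at the aldehyde.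

Step 15
Reactants: 21 2',6'-dihydroxy-4'-methoxyacetophenone
Product: 22 2'-benzyloxy-6'-hydroxy-4'-methoxyacetophenone
Conditions: BnBr (1.05 equiv), K2CO3, acetone, reflux
Reagents that add atoms: benzyl bromide, BrCc1ccccc1
Why: Williamson mono-etherification; the two hydroxyls are equivalent, and after the first alkylation the remaining one is locked in a hydrogen bond to the ketone, which disfavours a second alkylation.

Step 16
Reactants: 22 2'-benzyloxy-6'-hydroxy-4'-methoxyacetophenone
Product: 23 tert-butyl 3-(2-benzyloxy-6-hydroxy-4-methoxyphenyl)-3-oxopropanoate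
Conditions: LiN(SiMe3)2 (3.3 equiv), THF, −78 °C; Boc2O, −78 → 0 °C; aq. NH4Cl
Reagents that add atoms: di-tert-butyl dicarbonate, CC(C)(C)OC(=O)OC(=O)OC(C)(C)C
Why: Crossed Claisen-type C-acylation of the phenoxide–enolate dianion, the enolate carbon being its most nucleophilic site as in the C-acylation of lithiated 2-hydroxyacetophenones; the third equivalent of base is taken up by the acidic product, and any O-carbonate formed should transfer to carbon under the excess base (Baker–Venkataraman-type shift).

Step 17
Reactants: 20 4-benzyloxy-3-(5-benzyloxy-7,4'-dimethoxyflavon-8-yl)benzaldehyde; 23 tert-butyl 3-(2-benzyloxy-6-hydroxy-4-methoxyphenyl)-3-oxopropanoate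
Product: 24 tert-butyl 2-(2-benzyloxy-6-hydroxy-4-methoxybenzoyl)-3-[4-benzyloxy-3-(5-benzyloxy-7,4'-dimethoxyflavon-8-yl)phenyl]prop-2-enoate (mixture of alkene isomers)
Conditions: piperidine (10 mol%), AcOH (10 mol%), 4 Å molecular sieves, toluene, 23 °C
Reagents that add atoms: none
Why: Knoevenagel condensation through the iminium ion of the aldehyde; the buffered, room-temperature conditions and the hydrogen bond of the phenol to the ketone should hold back uncatalysed ring closure, and the alkene mixture is carried on as such.

Step 18
Reactants: 24 tert-butyl 2-(2-benzyloxy-6-hydroxy-4-methoxybenzoyl)-3-[4-benzyloxy-3-(5-benzyloxy-7,4'-dimethoxyflavon-8-yl)phenyl]prop-2-enoate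
Product: 27 (2S)-5-benzyloxy-2-[4-benzyloxy-3-(5-benzyloxy-7,4'-dimethoxyflavon-8-yl)phenyl]-7-methoxychroman-4-one, via tert-butyl flavanone-3-carboxylate 25 (not isolated), via flavanone-3-carboxylic acid 26 (not isolated)
Conditions: 1-[3,5-bis(trifluoromethyl)phenyl]-3-[(9R)-6'-methoxycinchonan-9-yl]thiourea (quinidine-derived, 10 mol%), toluene, −25 °C; then TsOH·H2O, toluene, 80 °C
Reagents that add atoms: none
Why: Bifunctional thiourea-catalysed intramolecular oxa-Michael addition (6-endo-trig), in which the thiourea binds the β-ketoester and the quinuclidine nitrogen directs the phenol to one face of the alkylidene, setting C2 as S by catalyst control; TsOH then cleaves the tert-butyl ester and the β-keto acid loses CO2, which removes the inconsequential C3 centre without touching C2.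

Step 19
Reactants: 27 (2S)-5-benzyloxy-2-[4-benzyloxy-3-(5-benzyloxy-7,4'-dimethoxyflavon-8-yl)phenyl]-7-methoxychroman-4-one
Product: 28 target
Conditions: H2 (1 atm), Pd/C, EtOAc/MeOH, 23 °C
Reagents that add atoms: none
Why: Hydrogenolysis of three aryl benzyl ethers under neutral conditions, which should not epimerise C2; at atmospheric pressure and with monitored uptake the flavone C2=C3 bond, the flavanone ketone and the C2–O1 bond are expected to survive.

## Compound list

1 | acacetin (5,7-dihydroxy-4'-methoxyflavone) | COc1ccc(-c2cc(=O)c3c(O)cc(O)cc3o2)cc1 | starting material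
2 | allyl bromide | C=CCBr | starting material
3 | 7-allyloxy-5-hydroxy-4'-methoxyflavone | COc1ccc(-c2cc(=O)c3c(O)cc(OCC=C)cc3o2)cc1 | intermediate
4 | 7-allyloxy-5-benzyloxy-4'-methoxyflavone | COc1ccc(-c2cc(=O)c3c(OCc4ccccc4)cc(OCC=C)cc3o2)cc1 | intermediate
5 | 8-allyl-5-benzyloxy-7-hydroxy-4'-methoxyflavone | COc1ccc(-c2cc(=O)c3c(OCc4ccccc4)cc(O)c(CC=C)c3o2)cc1 | intermediate
6 | 8-allyl-5-benzyloxy-7,4'-dimethoxyflavone | COc1ccc(-c2cc(=O)c3c(OCc4ccccc4)cc(OC)c(CC=C)c3o2)cc1 | intermediate
7 | 2-(5-benzyloxy-7,4'-dimethoxyflavon-8-yl)acetaldehyde | COc1ccc(-c2cc(=O)c3c(OCc4ccccc4)cc(OC)c(CC=O)c3o2)cc1 | intermediate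
8 | ethynylmagnesium bromide | C#C[Mg]Br | starting material
9 | rac-1-(5-benzyloxy-7,4'-dimethoxyflavon-8-yl)but-3-yn-2-ol (racemic carbinol) | COc1ccc(-c2cc(=O)c3c(OCc4ccccc4)cc(OC)c(CC(O)C#C)c3o2)cc1 | intermediate
10 | 1-(5-benzyloxy-7,4'-dimethoxyflavon-8-yl)but-3-yn-2-one | COc1ccc(-c2cc(=O)c3c(OCc4ccccc4)cc(OC)c(CC(=O)C#C)c3o2)cc1 | intermediate
11 | (E)-1-(5-benzyloxy-7,4'-dimethoxyflavon-8-yl)-4-methoxybut-3-en-2-one | COc1ccc(-c2cc(=O)c3c(OCc4ccccc4)cc(OC)c(CC(=O)/C=C/OC)c3o2)cc1 | intermediate
12 | 5-benzyloxy-8-[(1Z,3E)-2-(tert-butyldimethylsilyloxy)-4-methoxybuta-1,3-dien-1-yl]-7,4'-dimethoxyflavone | COc1ccc(-c2cc(=O)c3c(OCc4ccccc4)cc(OC)c(/C=C(O[Si](C)(C)C(C)(C)C)/C=C/OC)c3o2)cc1 | intermediate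
13 | methyl propiolate | C#CC(=O)OC | starting material
14 | methyl 3-(5-benzyloxy-7,4'-dimethoxyflavon-8-yl)-4-(tert-butyldimethylsilyloxy)-6-methoxycyclohexa-1,4-diene-1-carboxylate (mixture of diastereomers, not isolated) | COc1ccc(-c2cc(=O)c3c(OCc4ccccc4)cc(OC)c(C5C=C(C(=O)OC)C(OC)C=C5O[Si](C)(C)C(C)(C)C)c3o2)cc1 | intermediate
15 | methyl 3-(5-benzyloxy-7,4'-dimethoxyflavon-8-yl)-4-hydroxybenzoate | COc1ccc(-c2cc(=O)c3c(OCc4ccccc4)cc(OC)c(-c4cc(C(=O)OC)ccc4O)c3o2)cc1 | intermediate
16 | methyl 4-benzyloxy-3-(5-benzyloxy-7,4'-dimethoxyflavon-8-yl)benzoate | COc1ccc(-c2cc(=O)c3c(OCc4ccccc4)cc(OC)c(-c4cc(C(=O)OC)ccc4OCc5ccccc5)c3o2)cc1 | intermediate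
17 | 4-benzyloxy-3-(5-benzyloxy-7,4'-dimethoxyflavon-8-yl)benzoic acid | COc1ccc(-c2cc(=O)c3c(OCc4ccccc4)cc(OC)c(-c4cc(C(=O)O)ccc4OCc5ccccc5)c3o2)cc1 | intermediate
18 | 4-benzyloxy-3-(5-benzyloxy-7,4'-dimethoxyflavon-8-yl)benzoic isobutyl carbonic anhydride (not isolated) | COc1ccc(-c2cc(=O)c3c(OCc4ccccc4)cc(OC)c(-c4cc(C(=O)OC(=O)OCC(C)C)ccc4OCc5ccccc5)c3o2)cc1 | intermediate
19 | 5-benzyloxy-8-[2-benzyloxy-5-(hydroxymethyl)phenyl]-7,4'-dimethoxyflavone | COc1ccc(-c2cc(=O)c3c(OCc4ccccc4)cc(OC)c(-c4cc(CO)ccc4OCc5ccccc5)c3o2)cc1 | intermediate
20 | 4-benzyloxy-3-(5-benzyloxy-7,4'-dimethoxyflavon-8-yl)benzaldehyde | COc1ccc(-c2cc(=O)c3c(OCc4ccccc4)cc(OC)c(-c4cc(C=O)ccc4OCc5ccccc5)c3o2)cc1 | intermediate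
21 | 2',6'-dihydroxy-4'-methoxyacetophenone | CC(=O)c1c(O)cc(OC)cc1O | starting material
22 | 2'-benzyloxy-6'-hydroxy-4'-methoxyacetophenone | CC(=O)c1c(O)cc(OC)cc1OCc1ccccc1 | intermediate
23 | tert-butyl 3-(2-benzyloxy-6-hydroxy-4-methoxyphenyl)-3-oxopropanoate | CC(C)(C)OC(=O)CC(=O)c1c(O)cc(OC)cc1OCc1ccccc1 | intermediate
24 | tert-butyl 2-(2-benzyloxy-6-hydroxy-4-methoxybenzoyl)-3-[4-benzyloxy-3-(5-benzyloxy-7,4'-dimethoxyflavon-8-yl)phenyl]prop-2-enoate (mixture of alkene isomers) | COc1ccc(-c2cc(=O)c3c(OCc4ccccc4)cc(OC)c(-c4cc(C=C(C(=O)OC(C)(C)C)C(=O)c6c(O)cc(OC)cc6OCc7ccccc7)ccc4OCc5ccccc5)c3o2)cc1 | intermediate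
25 | tert-butyl (2S)-5-benzyloxy-2-[4-benzyloxy-3-(5-benzyloxy-7,4'-dimethoxyflavon-8-yl)phenyl]-7-methoxy-4-oxochromane-3-carboxylate (C3 epimers and enol form, not isolated) | COc1ccc(-c2cc(=O)c3c(OCc4ccccc4)cc(OC)c(-c4cc([C@@H]5C(C(=O)OC(C)(C)C)C(=O)c6c(OCc7ccccc7)cc(OC)cc6O5)ccc4OCc8ccccc8)c3o2)cc1 | intermediate
26 | (2S)-5-benzyloxy-2-[4-benzyloxy-3-(5-benzyloxy-7,4'-dimethoxyflavon-8-yl)phenyl]-7-methoxy-4-oxochromane-3-carboxylic acid (C3 epimers, not isolated) | COc1ccc(-c2cc(=O)c3c(OCc4ccccc4)cc(OC)c(-c4cc([C@@H]5C(C(=O)O)C(=O)c6c(OCc7ccccc7)cc(OC)cc6O5)ccc4OCc8ccccc8)c3o2)cc1 | intermediate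
27 | (2S)-5-benzyloxy-2-[4-benzyloxy-3-(5-benzyloxy-7,4'-dimethoxyflavon-8-yl)phenyl]-7-methoxychroman-4-one | COc1ccc(-c2cc(=O)c3c(OCc4ccccc4)cc(OC)c(-c4cc([C@@H]5CC(=O)c6c(OCc7ccccc7)cc(OC)cc6O5)ccc4OCc8ccccc8)c3o2)cc1 | intermediate
28 | (2S)-5-hydroxy-2-[4-hydroxy-3-(5-hydroxy-7,4'-dimethoxyflavon-8-yl)phenyl]-7-methoxychroman-4-one | COc1ccc(-c2cc(=O)c3c(O)cc(OC)c(-c4cc([C@@H]5CC(=O)c6c(O)cc(OC)cc6O5)ccc4O)c3o2)cc1 | target

## Step count and least certain steps

Total step count: 19. Longest linear sequence: 17 steps (steps 1–14, then 17–19); steps 15 and 16 form a two-step branch.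

**Step 10 (key step).** The most likely failure is a slow cycloaddition. The diene terminus that must bond carries an aryl group with two ortho substituents, twisted over the diene face. Hydrolysis, geometric isomerisation or polymerisation of the sensitive silyloxydiene could then outrun the [4+2] event at the temperature required.
Fallback: form the biaryl bond directly and give up the cycloaddition. It sets out from acacetin 1 and comes back at aldehyde 20. Compound 1 is methylated at O7 (MeI, K2CO3) to 5-hydroxy-7,4'-dimethoxyflavone F1 and benzylated at O5 (BnBr, K2CO3, DMF) to 5-benzyloxy-7,4'-dimethoxyflavone F2. Iodination (N-iodosuccinimide, CF3CO2H) should give 5-benzyloxy-8-iodo-7,4'-dimethoxyflavone F3, C8 being the expected site once O5 is alkylated. Suzuki–Miyaura coupling (Pd(OAc)2, SPhos, K3PO4, toluene/H2O) with 4-benzyloxy-3-(4,4,5,5-tetramethyl-1,3,2-dioxaborolan-2-yl)benzaldehyde F4 would give 20. F4 is made by Miyaura borylation (B2pin2, PdCl2(dppf), KOAc) of commercial 4-benzyloxy-3-bromobenzaldehyde. This reserve route has its own risks: the site of iodination, protodeboronation, and a coupling with three ortho substituents.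

**Step 18.** The most likely failure is loss of enantiopurity. It could arise from uncatalysed background addition of the phenol. It could also arise from reversible ring opening during the acidic decarboxylation at 80 °C, which the para-benzyloxy ring B favours by stabilising positive charge at C2.
Fallback: resolution in place of asymmetric catalysis. It sets out from 24 and comes back at 27. Compound 24 is cyclised without chiral control (Et3N, toluene) and decarboxylated (TsOH) to racemic 5-benzyloxy-2-[4-benzyloxy-3-(5-benzyloxy-7,4'-dimethoxyflavon-8-yl)phenyl]-7-methoxychroman-4-one F5. Preparative chromatography on a chiral stationary phase gives 27. The (2R)-enantiomer F6 is returned to F5 by mild base through reversible chalcone opening and recycled.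

**Step 3.** The most likely failure is partial migration of the allyl group to C6, or thermal loss or migration of the benzyl group at 200 °C.
Fallback: attach the two-carbon unit by cross-coupling. It sets out from 1 and comes back at aldehyde 7. Compound 1 is taken through 5-hydroxy-7,4'-dimethoxyflavone F1 and 5-benzyloxy-7,4'-dimethoxyflavone F2 to 5-benzyloxy-8-iodo-7,4'-dimethoxyflavone F3, as described for step 10. F3 is coupled (PdCl2(dppf), K2CO3, dioxane/H2O) with commercial (E)-2-(2-ethoxyvinyl)-4,4,5,5-tetramethyl-1,3,2-dioxaborolane to 5-benzyloxy-8-[(E)-2-ethoxyvinyl]-7,4'-dimethoxyflavone F7. Dilute HCl in THF hydrolyses the enol ether to 7.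

**Step 6.** The most likely failure is deprotonation of the acidic benzylic α-CH2 of the arylacetaldehyde by the Grignard reagent, leading to enolisation and self-aldol, with attack at the flavone as a lesser risk.
Fallback: a non-basic acylation. It sets out from 7 and comes back at ynone 10. Pinnick oxidation (NaClO2, NaH2PO4, 2-methyl-2-butene) gives (5-benzyloxy-7,4'-dimethoxyflavon-8-yl)acetic acid F8. Oxalyl chloride converts it to (5-benzyloxy-7,4'-dimethoxyflavon-8-yl)acetyl chloride F9. A PdCl2(PPh3)2-catalysed Stille acylation with tributyl(ethynyl)stannane then gives 10.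

**Step 13.** The most likely failure is hydride delivery to the wrong carbonyl: the carbonate carbon of 18 (which returns acid 17) or, on longer exposure, the flavone. The electron-rich aroyl carbon is the least electrophilic of the activated positions.
Fallback: a hydride-free reduction that also skips alcohol 19. It sets out from acid 17 and comes back at aldehyde 20. Oxalyl chloride with catalytic DMF gives 4-benzyloxy-3-(5-benzyloxy-7,4'-dimethoxyflavon-8-yl)benzoyl chloride F10, which Bu3SnH with Pd(PPh3)4 reduces to 20.

## Further compounds

F1 | step 10 | 5-hydroxy-7,4'-dimethoxyflavone | COc1ccc(-c2cc(=O)c3c(O)cc(OC)cc3o2)cc1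
F2 | step 10 | 5-benzyloxy-7,4'-dimethoxyflavone | COc1ccc(-c2cc(=O)c3c(OCc4ccccc4)cc(OC)cc3o2)cc1
F3 | step 10 | 5-benzyloxy-8-iodo-7,4'-dimethoxyflavone | COc1ccc(-c2cc(=O)c3c(OCc4ccccc4)cc(OC)c(I)c3o2)cc1
F4 | step 10 | 4-benzyloxy-3-(4,4,5,5-tetramethyl-1,3,2-dioxaborolan-2-yl)benzaldehyde | O=Cc1ccc(OCc2ccccc2)c(B2OC(C)(C)C(C)(C)O2)c1
F5 | step 18 | racemic 5-benzyloxy-2-[4-benzyloxy-3-(5-benzyloxy-7,4'-dimethoxyflavon-8-yl)phenyl]-7-methoxychroman-4-one | COc1ccc(-c2cc(=O)c3c(OCc4ccccc4)cc(OC)c(-c4cc(C5CC(=O)c6c(OCc7ccccc7)cc(OC)cc6O5)ccc4OCc8ccccc8)c3o2)cc1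
F6 | step 18 | (2R)-5-benzyloxy-2-[4-benzyloxy-3-(5-benzyloxy-7,4'-dimethoxyflavon-8-yl)phenyl]-7-methoxychroman-4-one | COc1ccc(-c2cc(=O)c3c(OCc4ccccc4)cc(OC)c(-c4cc([C@H]5CC(=O)c6c(OCc7ccccc7)cc(OC)cc6O5)ccc4OCc8ccccc8)c3o2)cc1
F7 | step 3 | 5-benzyloxy-8-[(E)-2-ethoxyvinyl]-7,4'-dimethoxyflavone | COc1ccc(-c2cc(=O)c3c(OCc4ccccc4)cc(OC)c(/C=C/OCC)c3o2)cc1
F8 | step 6 | (5-benzyloxy-7,4'-dimethoxyflavon-8-yl)acetic acid | COc1ccc(-c2cc(=O)c3c(OCc4ccccc4)cc(OC)c(CC(=O)O)c3o2)cc1
F9 | step 6 | (5-benzyloxy-7,4'-dimethoxyflavon-8-yl)acetyl chloride | COc1ccc(-c2cc(=O)c3c(OCc4ccccc4)cc(OC)c(CC(=O)Cl)c3o2)cc1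
F10 | step 13 | 4-benzyloxy-3-(5-benzyloxy-7,4'-dimethoxyflavon-8-yl)benzoyl chloride | COc1ccc(-c2cc(=O)c3c(OCc4ccccc4)cc(OC)c(-c4cc(C(=O)Cl)ccc4OCc5ccccc5)c3o2)cc1
A1 | alternative 1 | (2S)-2-[4-benzyloxy-3-(5-benzyloxy-7,4'-dimethoxyflavon-8-yl)phenyl]-5-hydroxy-7-methoxychroman-4-one | COc1ccc(-c2cc(=O)c3c(OCc4ccccc4)cc(OC)c(-c4cc([C@@H]5CC(=O)c6c(O)cc(OC)cc6O5)ccc4OCc7ccccc7)c3o2)cc1
A2 | alternative 1 | (2S)-2-[4-benzyloxy-3-(5-benzyloxy-7,4'-dimethoxyflavon-8-yl)phenyl]-5-(phenylsulfinyl)-2,3-dihydro-4H-pyran-4-one (sulfur configuration not defined) | COc1ccc(-c2cc(=O)c3c(OCc4ccccc4)cc(OC)c(-c4cc([C@@H]5CC(=O)C(S(=O)c6ccccc6)=CO5)ccc4OCc7ccccc7)c3o2)cc1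
A3 | alternative 1 | 1,3-dimethoxy-1-(trimethylsilyloxy)buta-1,3-diene | C=C(OC)C=C(OC)O[Si](C)(C)C
A4 | alternative 2 | 4'-O-acetyl-5,5''-di-O-methyl derivative of the target | COc1ccc(-c2cc(=O)c3c(OC)cc(OC)c(-c4cc([C@@H]5CC(=O)c6c(OC)cc(OC)cc6O5)ccc4OC(C)=O)c3o2)cc1
A5 | alternative 2 | (3S)-3-[4-acetoxy-3-(5,7,4'-trimethoxyflavon-8-yl)phenyl]-3-(3,5-dimethoxyphenoxy)propanoic acid | COc1ccc(-c2cc(=O)c3c(OC)cc(OC)c(-c4cc([C@H](CC(=O)O)Oc5cc(OC)cc(OC)c5)ccc4OC(C)=O)c3o2)cc1
A6 | alternative 3 | 8-(2-benzyloxy-5-bromophenyl)-5,7,4'-trimethoxyflavone | COc1ccc(-c2cc(=O)c3c(OC)cc(OC)c(-c4cc(Br)ccc4OCc5ccccc5)c3o2)cc1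
A7 | alternative 3 | 2'-benzyloxy-5'-bromo-3-iodo-4,6-dimethoxybiphenyl-2-ol | COc1cc(OC)c(-c2cc(Br)ccc2OCc2ccccc2)c(O)c1I
A8 | alternative 3 | 4-ethynylanisole | C#Cc1ccc(OC)cc1
A9 | alternative 3 | carbon monoxide | [C-]#[O+]
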